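(Readings and results were generated by integration for substances that don't exist, noise included.)

Count the turns that the catalyst in Sunday's flask made before its run went flat, then test that count on a fresh dose. I followed Sunday's flask, the one asked about, with Saturday's earlier run beside it.

| flask | substrate | reagent | free catalyst | temperature | remark | time |
|---|---|---|---|---|---|---|
| Sunday's | 0.30 M | 0.27 M | 15 mM | 90 °C | the very flask that is asked about, followed so far |  |
| Saturday's | 0.30 M | 0.27 M | 22 mM | 75 °C | run made earlier |  |
| flask | 0.30 M | 0.270 M | 15 mM | 90 °C |  | 1.5 h |

- Sunday's (time / min: product / %): 6.00: 4.4; 10.0: 7.1; 20.0: 10.6; 40.0: 13.4; 80.0: 13.7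
- Saturday's (time / min: product / %): 2.00: 0.7; 5.00: 3.4; 10.0: 7.5; 15.0: 11.7; 20.0: 15.1

(scatter of a reading: 1 percentage point)

- dawn: change nothing and wait 50 min more
- summer: at 1.5 h take out 90 % of the product then present, then wait 50 min
- dusk: at 1.5 h add free catalyst, 100 % of the amount charged, then wait 50 min
- autumn: at 1.5 h add reagent, 100 % of the amount charged, then wait 50 min
- noon: at 1.5 h raise the temperature by 25 K, then wait 50 min

- product that was removed still counts
- additions bring no volume worth counting

- product, in percent of the substrate first charged, at 1.5 h
- the option that brings most further product ("none" if no option brings more than 2 percentage points) (dawn / summer / dusk / autumn / noon / none)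
- product present, with what was taken out counted in, in percent of the substrate first charged, after dusk
- product present, with what was taken out counted in, in percent of the substrate first charged, after noon

I read Sunday's table downward. Product climbed at first, but between the last two rows it gained 0.3 percentage points, less than the scatter of 1 point, so I took Sunday's flask as flat. That reading of 13.7 % lay far below the 90.0 % allowed by the reagent, the limiting reagent, so I looked to the catalyst and not to the charges.

Then I read across. After 20.0 min, Saturday's run stood at 15.1 %, higher than Sunday's 10.6 % at that time, and it was still gaining 3.4 points between its last rows, so Saturday's run showed no ceiling.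

I carried one number from Sunday's flask: 2.74 turns, the product at the plateau over the catalyst charged, which is the turnover number. Saturday's run had reached 2.06 turns at its last row, unfinished.

If a fresh dose in Sunday's flask turned as often, dusk would add 14 points, so I reckoned 27.4 % after dusk. I expected about 13.7 % at the asked time and the same after noon, since heating adds no catalyst.

The forecast gave 13.8 % for now, dusk as best, 25.5 % after dusk and 13.9 % after noon. Its ground was this: “The likeliest cause is time-dependent thermal catalyst death”. It reckoned the second burst in half-lives, and its dusk figure came out lower than mine.

The flask gave 14.5 % at the asked time and 14.5 % after noon. The best option was dusk, with a gain of 26 points and 40.0 % in the end, while the other options each stayed below 2 points.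

    substrate + free catalyst → free catalyst + open intermediate (k = 0.110 M⁻¹ s⁻¹, Ea = 78.0 kJ mol⁻¹)
    free catalyst + open intermediate ⇌ catalyst intermediate (K = 1.80 M⁻¹, k = 0.740 M⁻¹ s⁻¹, Ea = 49.0 kJ mol⁻¹, ΔH = −59.0 kJ mol⁻¹)
    reagent + catalyst intermediate → free catalyst + product (k = 0.200 M⁻¹ s⁻¹, Ea = 76.0 kJ mol⁻¹)
    reagent + free catalyst → spent catalyst (k = 0.00830 M⁻¹ s⁻¹, Ea = 85.0 kJ mol⁻¹)
    (constants at 90 °C)

The dusk dose in the flask made 5.10 turns, twice the 2.74 I had carried, so my 27.4 % fell short as well. When it went in, after 90.0 min, the flask held [open intermediate] = 0.123 M. The neighbouring flask had 1.2 M of substrate and the same catalyst. Carried unchanged, 2.74 turns predict 3.42 % of its substrate. It gave 15.2 %, which is 12.2 turns. After 90.0 min that neighbour held [open intermediate] = 0.604 M, with spent catalyst at 95.3 %.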